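The route rests on disconnecting the bond between C2 of the dihydropyran ring and the phloroglucinol-derived 2-aryl ring. C2 is an O1-bound, acetal-level carbon and at the same time benzylic to a ring whose CH positions are strongly nucleophilic; the neighbouring C3 carries the isopropyl group. The key step therefore ionises an enantioenriched (3S)-chroman-2-ol (anomer mixture, A ring with 5,7-benzyl ethers) to its cyclic oxocarbenium ion and traps it with phloroglucinol itself, stereoconvergently giving the 2,3-trans 2-arylchroman. The lactol comes from an aminocatalytic aldehyde addition to an o-quinone methide; double formylation and debenzylation finish the synthesis.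

Key step: step 6

Remark: chroman numbering is used (O1, C2, C3, C4, C4a, C5–C8, C8a; A ring = acylated benzo ring, B ring = 2-aryl ring); the target is read as the 2,3-trans (2R,3S) isomer, and lactol 10 is carried on as its mixture of C2 anomers.

Step 1
Reactants: 1 phloroglucinol; 2 3-methylbutanoyl chloride (isovaleryl chloride)
Product: 3 1-(2,4,6-trihydroxyphenyl)-3-methylbutan-1-one
Conditions: AlCl3 (4 equiv), CH2Cl2/MeNO2, 0 °C→rt; aq. HCl
Reagents that add atoms: none
Why: Friedel–Crafts acylation of the C3-symmetric triphenol should stop after one acyl group because the chelated ketone deactivates the ring; no stereocentre is formed.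

Step 2
Reactants: 3 1-(2,4,6-trihydroxyphenyl)-3-methylbutan-1-one
Product: 5 1-[4-(allyloxy)-2,6-bis(benzyloxy)phenyl]-3-methylbutan-1-one, via 4-O-allyl ether 4 (not isolated)
Conditions: allyl bromide (1.0 equiv), K2CO3 (1.1 equiv), DMF, 0 °C→rt; then BnBr (2.5 equiv), K2CO3 (3 equiv), 60 °C
Reagents that add atoms: allyl bromide C=CCBr; benzyl bromide BrCc1ccccc1
Why: Williamson etherification in which the non-chelated, most acidic para-OH should take the single equivalent of allyl bromide first and the two ketone-chelated ortho-OH groups are then benzylated on heating, so that the future O1 carries a group orthogonal to the benzyl ethers of the future O5 and O7.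

Step 3
Reactants: 5 1-[4-(allyloxy)-2,6-bis(benzyloxy)phenyl]-3-methylbutan-1-one
Product: 6 1-[2,6-bis(benzyloxy)-4-hydroxyphenyl]-3-methylbutan-1-one
Conditions: Pd(PPh3)4 (5 mol %), morpholine (5 equiv), THF, rt
Reagents that add atoms: none
Why: Tsuji–Trost-type Pd(0) deallylation (π-allyl transfer to morpholine) should free only the para-phenol, the benzyl ethers and the ketone being inert.

Step 4
Reactants: 6 1-[2,6-bis(benzyloxy)-4-hydroxyphenyl]-3-methylbutan-1-one
Product: 7 1-[2,6-bis(benzyloxy)-4-hydroxy-3-(tosylmethyl)phenyl]-3-methylbutan-1-one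
Conditions: 37% aq. CH2O (1.2 equiv), TolSO2Na (1.5 equiv), HCO2H/H2O, rt
Reagents that add atoms: formaldehyde C=O; sodium p-toluenesulfinate Cc1ccc(cc1)S(=O)[O-].[Na+]
Why: Mannich-type three-component sulfonylmethylation (phenol, formaldehyde, sulfinate) can only occur ortho to the free OH (the two ortho positions are equivalent, the para position is blocked) and should give a bench-stable o-quinone methide precursor.

Step 5
Reactants: 7 1-[2,6-bis(benzyloxy)-4-hydroxy-3-(tosylmethyl)phenyl]-3-methylbutan-1-one; 8 3-methylbutanal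
Product: 10 1-[(3S)-5,7-bis(benzyloxy)-2-hydroxy-3-isopropylchroman-6-yl]-3-methylbutan-1-one (C2 anomers), via o-quinone methide 9 (not isolated)
Conditions: 8 (3 equiv), (S)-α,α-diphenylprolinol trimethylsilyl ether (20 mol %), Na2CO3 (1.5 equiv), CH2Cl2, 0 °C→rt
Reagents that add atoms: none
Why: Base-induced 1,4-elimination of sulfinate gives o-quinone methide 9, whose only possible carbonyl oxygen is the future O1, and the E-enamine of 8 should add to its CH2 on the face remote from the CPh2OTMS group (aminocatalytic Michael addition–hemiacetalisation), which sets C3 as S and closes the lactol on O1 alone.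

Step 6
Reactants: 10 1-[(3S)-5,7-bis(benzyloxy)-2-hydroxy-3-isopropylchroman-6-yl]-3-methylbutan-1-one; 1 phloroglucinol
Product: 12 1-[(2R,3S)-5,7-bis(benzyloxy)-3-isopropyl-2-(2,4,6-trihydroxyphenyl)chroman-6-yl]-3-methylbutan-1-one, via oxocarbenium ion 11 (not isolated)
Conditions: 1 (6 equiv), BF3·OEt2 (1.5 equiv), MeCN/CH2Cl2, −40→−10 °C; cold aq. NaHCO3
Reagents that add atoms: none
Why: BF3 ionises both anomers of lactol 10 to the same benzo-fused cyclic oxocarbenium ion 11 (O1=C2), which a ring CH of phloroglucinol captures at C2 by electrophilic aromatic substitution, possibly through a reversible O-aryl acetal and O→C shift. The closest known reaction type is the Lewis acid mediated aryl C-glycosylation (Friedel–Crafts arylation) of lactols or glycosyl acetates with phloroglucinol-type phenols. No ring is closed, since the dihydropyran ring (O1, C2, C3, C4, C4a, C8a) is already present and only the C2–aryl bond is made. The new stereocentre C2 is controlled by the C3 isopropyl group: the arene should add anti to it to give the 2,3-trans (2R,3S) adduct, which is also the diequatorial thermodynamic isomer, so that both anomers and any cis adduct (through acid-reversible ipso-protonation or C2–O1 ionisation, O5 being benzylated) converge on one configuration. The step needs phloroglucinol (three equivalent CH positions, hence no regiochemical issue) to outcompete C8 of the A ring and to react only once, which the ketone and full O-alkylation of the A ring and the excess of phloroglucinol secure, and it needs C3 to survive, which the low temperature and fast capture should secure against loss of H3 from 11 to the 4H-chromene.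

Step 7
Reactants: 12 1-[(2R,3S)-5,7-bis(benzyloxy)-3-isopropyl-2-(2,4,6-trihydroxyphenyl)chroman-6-yl]-3-methylbutan-1-one
Product: 14 5-[(2R,3S)-5,7-bis(benzyloxy)-3-isopropyl-6-(3-methylbutanoyl)chroman-2-yl]-2,4,6-trihydroxybenzene-1,3-dicarbaldehyde, via bis(iminium) salt 13 (not isolated)
Conditions: POCl3 (3 equiv), DMF (6 equiv), MeCN, 0 °C→rt; then H2O, 40 °C
Reagents that add atoms: N,N-dimethylformamide CN(C)C=O; water O
Why: Vilsmeier–Haack formylation should attack the two free CH positions of the trihydroxyphenyl ring, by far the most electron-rich ring, while the fully O-alkylated, ketone-bearing A ring (C8–H) should not react at this temperature, and hydrolysis of bis(iminium) salt 13 liberates the two aldehydes without touching C2 or C3.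

Step 8
Reactants: 14 5-[(2R,3S)-5,7-bis(benzyloxy)-3-isopropyl-6-(3-methylbutanoyl)chroman-2-yl]-2,4,6-trihydroxybenzene-1,3-dicarbaldehyde
Product: 15 5-[(2R,3S)-5,7-dihydroxy-3-isopropyl-6-(3-methylbutanoyl)chroman-2-yl]-2,4,6-trihydroxybenzene-1,3-dicarbaldehyde (CNP0551232.1)
Conditions: BCl3 (6 equiv), C6HMe5 (6 equiv), CH2Cl2, −78 °C; MeOH, then H2O
Reagents that add atoms: none
Why: BCl3 with pentamethylbenzene as benzyl cation scavenger (non-reductive debenzylation) should cleave the two benzyl ethers, both ortho to the chelating ketone, at −78 °C, where the aldehydes, the ketone and the C2–O1 ether of the now electron-poor diformyl ring survive and both stereocentres are retained.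

Compound list
1 | phloroglucinol (benzene-1,3,5-triol) | Oc1cc(O)cc(O)c1 | starting material
2 | 3-methylbutanoyl chloride | CC(C)CC(Cl)=O | starting material
3 | 1-(2,4,6-trihydroxyphenyl)-3-methylbutan-1-one | CC(C)CC(=O)c1c(O)cc(O)cc1O | intermediate
4 | 1-[4-(allyloxy)-2,6-dihydroxyphenyl]-3-methylbutan-1-one (not isolated) | CC(C)CC(=O)c1c(O)cc(OCC=C)cc1O | intermediate
5 | 1-[4-(allyloxy)-2,6-bis(benzyloxy)phenyl]-3-methylbutan-1-one | CC(C)CC(=O)c1c(OCc2ccccc2)cc(OCC=C)cc1OCc1ccccc1 | intermediate
6 | 1-[2,6-bis(benzyloxy)-4-hydroxyphenyl]-3-methylbutan-1-one | CC(C)CC(=O)c1c(OCc2ccccc2)cc(O)cc1OCc1ccccc1 | intermediate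
7 | 1-[2,6-bis(benzyloxy)-4-hydroxy-3-(tosylmethyl)phenyl]-3-methylbutan-1-one | CC(C)CC(=O)c1c(OCc2ccccc2)cc(O)c(CS(=O)(=O)c2ccc(C)cc2)c1OCc1ccccc1 | intermediate
8 | 3-methylbutanal (isovaleraldehyde) | CC(C)CC=O | starting material
9 | 3,5-bis(benzyloxy)-6-methylidene-4-(3-methylbutanoyl)cyclohexa-2,4-dien-1-one (o-quinone methide, not isolated) | CC(C)CC(=O)C1=C(OCc2ccccc2)C(=C)C(=O)C=C1OCc1ccccc1 | intermediate
10 | 1-[(3S)-5,7-bis(benzyloxy)-2-hydroxy-3-isopropylchroman-6-yl]-3-methylbutan-1-one (lactol, both C2 anomers) | CC(C)CC(=O)c1c(OCc2ccccc2)cc2c(c1OCc1ccccc1)C[C@@H](C(C)C)C(O)O2 | intermediate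
11 | (3S)-5,7-bis(benzyloxy)-3-isopropyl-6-(3-methylbutanoyl)-3,4-dihydro-2H-chromenylium hydroxytrifluoroborate (cyclic oxocarbenium ion, O1=C2, not isolated) | CC(C)CC(=O)c1c(OCc2ccccc2)cc2c(c1OCc1ccccc1)C[C@@H](C(C)C)C=[O+]2.O[B-](F)(F)F | intermediate
12 | 1-[(2R,3S)-5,7-bis(benzyloxy)-3-isopropyl-2-(2,4,6-trihydroxyphenyl)chroman-6-yl]-3-methylbutan-1-one (2,3-trans) | CC(C)CC(=O)c1c(OCc2ccccc2)cc2c(c1OCc1ccccc1)C[C@@H](C(C)C)[C@H](c1c(O)cc(O)cc1O)O2 | intermediate
13 | bis(N,N-dimethyliminium) dichloride corresponding to dialdehyde 14 (not isolated) | CC(C)CC(=O)c1c(OCc2ccccc2)cc2c(c1OCc1ccccc1)C[C@@H](C(C)C)[C@H](c1c(O)c(C=[N+](C)C)c(O)c(C=[N+](C)C)c1O)O2.[Cl-].[Cl-] | intermediate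
14 | 5-[(2R,3S)-5,7-bis(benzyloxy)-3-isopropyl-6-(3-methylbutanoyl)chroman-2-yl]-2,4,6-trihydroxybenzene-1,3-dicarbaldehyde | CC(C)CC(=O)c1c(OCc2ccccc2)cc2c(c1OCc1ccccc1)C[C@@H](C(C)C)[C@H](c1c(O)c(C=O)c(O)c(C=O)c1O)O2 | intermediate
15 | 5-[(2R,3S)-5,7-dihydroxy-3-isopropyl-6-(3-methylbutanoyl)chroman-2-yl]-2,4,6-trihydroxybenzene-1,3-dicarbaldehyde (CNP0551232.1) | CC(C)CC(=O)c1c(O)cc2c(c1O)C[C@@H](C(C)C)[C@H](c1c(O)c(C=O)c(O)c(C=O)c1O)O2 | target

Total step count: 8. Longest linear sequence: 8 steps (1 → 3 → 5 → 6 → 7 → 10 → 12 → 14 → 15); the second phloroglucinol unit enters directly in step 6.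

Steps most likely to fail

Step 6. The oxocarbenium ion may lose H3 to give the 4H-chromene and be reprotonated, which would erode the C3 configuration. Phloroglucinol may also be alkylated twice, or the anti addition may be incomplete. The fallback sets out from lactol 10, makes the same bond by carbonyl addition and returns at 12. Phloroglucinol 1 is converted with MOMCl/NaH (DMF, 0 °C) into 1,3,5-tris(methoxymethoxy)benzene F1. n-BuLi (THF, 0 °C) lithiates F1 between two MOM-oxy groups to give 2,4,6-tris(methoxymethoxy)phenyllithium F2. F2 (3 equiv, THF, −78 °C) deprotonates 10 and adds to the aldehyde form of the opened lactolate, the di-ortho-substituted ketone being far less electrophilic, to give 1-[2,6-bis(benzyloxy)-4-hydroxy-3-[(2S)-2-[hydroxy(2,4,6-tris(methoxymethoxy)phenyl)methyl]-3-methylbutyl]phenyl]-3-methylbutan-1-one F3 as both carbinol epimers. HCl in MeOH (rt) then removes the MOM groups and ionises the carbinol to the B-ring-stabilised benzylic cation. O1, the only free A-ring oxygen, captures this cation in a reversible 6-exo-trig closure that should settle on the trans chroman 12.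

Step 7. Formylation may also occur at C8 of the A ring, the second formylation may stall, and the acid formed may open the electron-rich 2-arylchroman at C2–O1 before the first formyl group has deactivated the B ring. The fallback sets out from lactol 10, brings both formyl groups in with the nucleophile and returns at 14, so that steps 6 and 7 are replaced. Lactol 10 is acetylated (Ac2O, pyridine, DMAP, 0 °C) to 1-[(3S)-2-acetoxy-5,7-bis(benzyloxy)-3-isopropylchroman-6-yl]-3-methylbutan-1-one F4. F4 is coupled with commercial 2,4,6-trihydroxyisophthalaldehyde (O=Cc1c(O)cc(O)c(C=O)c1O) under TMSOTf (MeCN, −20 °C→rt), by O-aryl acetal formation and O→C (Fries-type) rearrangement onto the single free ring carbon, to give 14. This nucleophile is much less reactive than phloroglucinol, which is why it is not the first choice.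

Step 5. Facial discrimination in the enamine attack may be insufficient, the o-quinone methide may oligomerise before capture, and the amine may epimerise the α-branched lactol. The fallback sets out from sulfone 7, replaces catalyst control by auxiliary control and returns at 10. (S)-4-Benzyl-3-(3-methylbutanoyl)oxazolidin-2-one (CC(C)CC(=O)N1[C@@H](Cc2ccccc2)COC1=O; NaHMDS, THF, −78 °C, 2.2 equiv) gives the sodium Z-enolate, one equivalent of which deprotonates 7 so that o-quinone methide 9 is released on warming to −40 °C. The enolate should add to 9 on the face away from the benzyl group to give (S)-4-benzyl-3-[(2S)-2-[2,4-bis(benzyloxy)-6-hydroxy-3-(3-methylbutanoyl)benzyl]-3-methylbutanoyl]oxazolidin-2-one F5. Et3N/DMAP in toluene at 60 °C lets the neighbouring phenol displace the auxiliary to give (3S)-5,7-bis(benzyloxy)-3-isopropyl-6-(3-methylbutanoyl)chroman-2-one F6. DIBAL-H (CH2Cl2, −78 °C) reduces this aryl lactone, far more electrophilic than the hindered ketone, to lactol 10.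

Further compounds
F1 | step 6 | 1,3,5-tris(methoxymethoxy)benzene | COCOc1cc(OCOC)cc(OCOC)c1
F2 | step 6 | 2,4,6-tris(methoxymethoxy)phenyllithium | [Li]c1c(OCOC)cc(OCOC)cc1OCOC
F3 | step 6 | 1-[2,6-bis(benzyloxy)-4-hydroxy-3-[(2S)-2-[hydroxy(2,4,6-tris(methoxymethoxy)phenyl)methyl]-3-methylbutyl]phenyl]-3-methylbutan-1-one (both carbinol epimers) | CC(C)CC(=O)c1c(OCc2ccccc2)cc(O)c(C[C@@H](C(C)C)C(O)c2c(OCOC)cc(OCOC)cc2OCOC)c1OCc1ccccc1
F4 | step 7 | 1-[(3S)-2-acetoxy-5,7-bis(benzyloxy)-3-isopropylchroman-6-yl]-3-methylbutan-1-one (both C2 anomers) | CC(C)CC(=O)c1c(OCc2ccccc2)cc2c(c1OCc1ccccc1)C[C@@H](C(C)C)C(OC(C)=O)O2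
F5 | step 5 | (S)-4-benzyl-3-[(2S)-2-[2,4-bis(benzyloxy)-6-hydroxy-3-(3-methylbutanoyl)benzyl]-3-methylbutanoyl]oxazolidin-2-one | CC(C)CC(=O)c1c(OCc2ccccc2)cc(O)c(C[C@@H](C(C)C)C(=O)N2[C@@H](Cc3ccccc3)COC2=O)c1OCc1ccccc1
F6 | step 5 | (3S)-5,7-bis(benzyloxy)-3-isopropyl-6-(3-methylbutanoyl)chroman-2-one | CC(C)CC(=O)c1c(OCc2ccccc2)cc2c(c1OCc1ccccc1)C[C@@H](C(C)C)C(=O)O2
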